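(The readings are simulated for an exercise; noise was put on by code.)

Start from how slowly the zeta run finishes: its substrate falls by 21 percentage points in the first 0.333 h, but by 4.8 points over the last 2.00 h. Waiting therefore buys you little there, and your choice for the next run is the charge of reagent.

common to all: substrate 0.041 M
- zeta: reagent in the second phase 0.038 M; run made earlier
- gamma: reagent in the second phase 0.13 M; run made earlier
- epsilon: reagent in the second phase 0.46 M; run made earlier
- elm: reagent in the second phase 0.0300 M; time 4.0 h; volume of the second phase over the first 0.50
- oak: reagent in the second phase 0.0600 M; time 4.0 h; volume of the second phase over the first 0.50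
- maple: reagent in the second phase 0.120 M; time 4.0 h; volume of the second phase over the first 0.50
- cedar: reagent in the second phase 0.250 M; time 4.0 h; volume of the second phase over the first 0.50
- larch: reagent in the second phase 0.500 M; time 4.0 h; volume of the second phase over the first 0.50

| run | time / h | target / % | substrate / % |
|---|---|---|---|
| zeta | 0.333 | 20.0 | 79.0 |
| zeta | 0.667 | 32.0 | 64.1 |
| zeta | 1.00 | 38.1 | 56.4 |
| zeta | 2.00 | 46.2 | 45.6 |
| zeta | 4.00 | 48.6 | 40.8 |
| gamma | 0.333 | 45.7 | 46.7 |
| gamma | 1.00 | 54.1 | 16.5 |
| gamma | 2.00 | 48.0 | 7.7 |
| gamma | 3.00 | 42.9 | 5.4 |
| gamma | 4.00 | 40.3 | 4.4 |
| epsilon | 0.333 | 50.4 | 10.2 |
| epsilon | 1.00 | 24.0 | 0.5 |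
| epsilon | 2.00 | 12.7 | 0.6 |
| epsilon | 3.00 | 9.2 | 0.4 |
| epsilon | 4.00 | 7.9 | 0.3 |

(scatter of a reading: 0.3 percentage points)

- in the second phase: reagent in the second phase; everything else is in the first
- charges count per volume of the first phase; a concentration in a rate is the amount of a species over the volume of its own phase; every rate counts per litre of the first phase
- the numbers in the tables scatter by 0.3 percentage points (one standard deviation)
- reactions considered so far: substrate + reagent in the reaction phase -> target; reagent in the reaction phase <-> reagent in the second phase; reagent in the reaction phase + target -> over-reaction product; reagent in the reaction phase -> decomposed reagent; 2 reagent in the reaction phase -> self-condensation product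
- the earlier runs hold the two phases in the same ratio of volumes as the flask asked about
- "hardly changes" means that all values lie within two and a half points (for a concentration: within two and a half percent of the largest)
- a step back or a flat step of under half a point counts as no turn

- amount of target at the end, in percent of the substrate charged for elm, oak, maple, cedar, larch, in this order
- how that number moves from the first to the last of them (rises all the way / falls, then rises / rises, then falls / falls all the way / hardly changes)

Target is made in proportion to [substrate][reagent in the reaction phase] and lost in proportion to f[target][reagent in the reaction phase]. The reagent cancels in the ratio of the two, so target follows the fraction s of substrate left: target = (s^f − s)/(1 − f). At the top of that curve, making equals loss, so f = s/target. Gamma's highest target reading gives a first answer of 0.305. That reading lies near the top, not on it, so go round using the end of gamma, where f = ln((1 − f)target + s)/ln s. Putting the first answer in returns 0.361, and once more returns the value I carry, a selectivity factor, rate constant of loss over rate constant of making, of 0.384. That last round still moved it by 0.0230, so take it as a rough value read from the gamma readings.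

The mark to watch is the substrate left at the top of the curve, 21.1%, where the curve puts target at 55.1%. Zeta ends above that mark with 40.8%, and gamma ends below it with 4.4%. Their values of ln(charged/left) are 0.896 and 3.12, a ratio of 3.48 for a charge ratio of 3.42. Taking them as proportional, the mark needs about 0.0659 M, so you charge oak.

The forecast, whose ground is that “both steps use the same reagent”, gives 43%, 54%, 43%, 21% and 7%: rises, then falls.

The flask gives 43.3%, 54.5%, 43.1%, 18.8% and 6.37%: rises, then falls, turning at 0.063 M.

    substrate + reagent in the reaction phase → target (k = 0.610 M⁻¹ min⁻¹)
    reagent in the reaction phase ⇌ reagent in the second phase, rate k2*([reagent in the reaction phase] - [reagent in the second phase]/K2) per volume of the first phase (partition coefficient = 0.490, kL = 0.0490 min⁻¹)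
    reagent in the reaction phase + target → over-reaction product (k = 0.240 M⁻¹ min⁻¹)
    reagent in the reaction phase → decomposed reagent (k = 0.00280 min⁻¹)
    2 reagent in the reaction phase → self-condensation product (k = 0.120 M⁻¹ min⁻¹)

Oak ends with 23% of its substrate left, beside the mark of 21.1%, and its target of 54.5% is the highest of the row. The main reason for the low target in larch is the over-reaction: with that step taken away, larch holds >99.9% of target instead of 6.37%. The carried factor also serves on cedar, where 0.44% of substrate left, put through the curve, gives 19.5% of target, and the cedar flask holds 18.8%.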